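**Strategy.** The cyclohexene is cut at its C1–C2 bond, C1 being the quaternary carbon (methyl, E-coumarinylvinyl) and C2 the ring CH that carries the second 7-methoxycoumarin-8-yl ring; this bond is the sigma bond of an ester-enolate [3,3] shift. One Ireland–Claisen rearrangement therefore forms that C–C bond, sets both stereocentres and generates the E-styryl alkene, while the single carbinol stereocentre is consumed. Its precursor is the (7-methoxycoumarin-8-yl)acetate of an (R)-configured coumarin-8-yl dienyl carbinol, both halves being C8-functionalised 7-methoxycoumarins. The acid is then converted into a vinyl group and the carbocycle is closed last by ring-closing metathesis onto the isopropenyl end.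

Key step: step 9

Assumption: the antipode of the chiral oxazoline–sulfonamide ligand in step 7 is taken to be the one that sends the alkenyl group to the Re face of the formyl group of 4 (Re-face attack gives the R carbinol); the sense is to be checked on a trial scale by MTPA ester analysis and the other antipode used if it is opposite.

In the names below, "7-methoxycoumarin-8-yl" stands for 7-methoxy-2-oxo-2H-chromen-8-yl.

Step 1
Reactants: 1 umbelliferone (7-hydroxy-2H-chromen-2-one)
Product: 3 7-hydroxy-2-oxo-2H-chromene-8-carbaldehyde, via Duff aldimine 2 (not isolated)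
Conditions: hexamethylenetetramine, CF3CO2H, 90 °C; then H2O, 60 °C
Reagents that add atoms: hexamethylenetetramine, C1N2CN3CN1CN(C2)C3; water, O
Why: Duff formylation, in which the iminium ion released from hexamethylenetetramine attacks C8 (the most nucleophilic position of a 7-hydroxycoumarin, ortho to the phenol), the benzylic amine is dehydrogenated by hydride transfer to aldimine 2 and water hydrolyses it to the aldehyde; no stereocentre is formed.

Step 2
Reactants: 3 7-hydroxy-2-oxo-2H-chromene-8-carbaldehyde
Product: 4 7-methoxy-2-oxo-2H-chromene-8-carbaldehyde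
Conditions: MeI, K2CO3, acetone, reflux
Reagents that add atoms: iodomethane, CI
Why: Williamson O-methylation of the phenoxide under mild carbonate conditions that leave the lactone and the aldehyde untouched; no stereocentre is formed.

Step 3
Reactants: 5 osthol (7-methoxy-8-(3-methylbut-2-en-1-yl)coumarin)
Product: 7 2-(7-methoxycoumarin-8-yl)acetaldehyde, via ozonide 6 (not isolated)
Conditions: O3, CH2Cl2, −78 °C (Sudan Red 7B end-point); then PPh3, −78 °C → rt
Reagents that add atoms: ozone, [O-][O+]=O
Why: Ozonolysis with reductive work-up, in which the electron-rich trisubstituted prenyl alkene is cleaved far faster than the conjugated, electron-poor C3=C4 bond of the coumarin and the dye end-point guards against over-oxidation; no stereocentre is formed.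

Step 4
Reactants: 7 2-(7-methoxycoumarin-8-yl)acetaldehyde
Product: 8 2-(7-methoxycoumarin-8-yl)acetic acid
Conditions: NaClO2, NaH2PO4, 2-methylbut-2-ene, t-BuOH/H2O, 0 °C → rt
Reagents that add atoms: sodium chlorite, [Na+].[O-]Cl=O
Why: Pinnick oxidation converts the enolisable arylacetaldehyde into the acid under buffered conditions, the alkene scavenger removing HOCl before it can chlorinate the methoxyarene; no stereocentre is formed.

Step 5
Reactants: 9 hex-5-yn-2-one
Product: 10 2-methylhex-1-en-5-yne
Conditions: Ph3PCH3Br, KOt-Bu, Et2O, 0 °C → rt; fractional distillation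
Reagents that add atoms: methyltriphenylphosphonium bromide, C[P+](c1ccccc1)(c1ccccc1)c1ccccc1.[Br-]
Why: Wittig methylenation of the methyl ketone, the ylide being too weak a base to consume the terminal alkyne and the volatile enyne being separable from Et2O through a short fractionating column; no stereocentre is formed.

Step 6
Reactants: 10 2-methylhex-1-en-5-yne
Product: 12 (1E)-1-iodo-2,5-dimethylhexa-1,5-diene, via alkenylalane 11 (not isolated)
Conditions: Me3Al, Cp2ZrCl2 (20 mol %), CH2Cl2, 0 °C → rt; then I2, THF, −30 → 0 °C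
Reagents that add atoms: trimethylaluminium, C[Al](C)C; iodine, II
Why: Zirconium-catalysed methylalumination (Negishi carboalumination) adds CH3 and Al syn across the terminal alkyne with the methyl on the internal carbon, the 1,1-disubstituted alkene being inert, and iodinolysis of the C–Al bond with retention fixes the E-trisubstituted geometry.

Step 7
Reactants: 4 7-methoxy-2-oxo-2H-chromene-8-carbaldehyde; 12 (1E)-1-iodo-2,5-dimethylhexa-1,5-diene
Product: 14 8-[(1R,2E)-1-hydroxy-3,6-dimethylhepta-2,6-dien-1-yl]-7-methoxycoumarin, via zirconium alkoxide 13 (not isolated)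
Conditions: CrCl2 (10 mol %), chiral oxazoline–sulfonamide ligand (11 mol %), proton sponge (11 mol %), NiCl2(dmp) (2 mol %; dmp = 2,9-dimethyl-1,10-phenanthroline), Mn, Cp2ZrCl2, LiCl, MeCN, rt; NaHCO3 (aq)
Reagents that add atoms: none
Why: Catalytic asymmetric Nozaki–Hiyama–Kishi alkenylation, in which nickel activates the alkenyl iodide with retention of geometry, the alkenyl group passes to trivalent chromium bound to the chiral sulfonamide and is delivered under ligand control to the Re face of the formyl group to set the (R)-carbinol, while Cp2ZrCl2 takes over the alkoxide as 13 so that Mn can turn the chromium over; the weakly basic organochromium spares the lactone.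

Step 8
Reactants: 14 8-[(1R,2E)-1-hydroxy-3,6-dimethylhepta-2,6-dien-1-yl]-7-methoxycoumarin; 8 2-(7-methoxycoumarin-8-yl)acetic acid
Product: 15 (1R,2E)-1-(7-methoxycoumarin-8-yl)-3,6-dimethylhepta-2,6-dien-1-yl 2-(7-methoxycoumarin-8-yl)acetate
Conditions: DCC, DMAP (cat.), CH2Cl2, 0 °C → rt; chromatography on Et3N-deactivated silica
Reagents that add atoms: none
Why: Steglich esterification, in which DCC activates the arylacetic acid and DMAP transfers the acyl group to the hindered secondary alcohol without acid, so the ionisable benzylic allylic C–O bond is not disturbed and the carbinol configuration is retained.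

Step 9
Reactants: 15 (1R,2E)-1-(7-methoxycoumarin-8-yl)-3,6-dimethylhepta-2,6-dien-1-yl 2-(7-methoxycoumarin-8-yl)acetate
Product: 18 (2R,3R)-2-(7-methoxycoumarin-8-yl)-3-[(E)-2-(7-methoxycoumarin-8-yl)ethenyl]-3,6-dimethylhept-6-enoic acid, via silyl ketene acetal 16 (not isolated), via silyl ester 17 (not isolated)
Conditions: LiN(SiMe3)2, Me3SiCl, Et3N, THF, −78 °C → rt; then 0.5 M HCl (aq)
Reagents that add atoms: none
Why: Ireland–Claisen rearrangement: LiN(SiMe3)2 removes the acidic arylacetate α-hydrogen at −78 °C with Me3SiCl present, and the resulting (Z)-silyl ketene acetal 16 (aryl cis to OSiMe3, the usual outcome for arylacetates) undergoes a concerted suprafacial [3,3] shift on warming, forming the bond between the acetate α-carbon and the methyl-bearing alkene terminus while the benzylic allylic C–O bond breaks and the alkene moves into conjugation with the coumarin. The closest known reaction type is the ester-enolate Claisen rearrangement of arylacetates of secondary allylic alcohols bearing a trisubstituted alkene, which builds vicinal tertiary and quaternary carbons with 1,3-chirality transfer. No ring is closed in this step; the six-membered chair exists only as the transition state. The quaternary centre is controlled by the (R)-carbinol together with the E-alkene of 15 (carbinol coumarinyl group equatorial, since an axial one would meet the axial alkene methyl 1,3-diaxially), and the aryl-bearing centre by the Z ketene-acetal geometry, so both should emerge R with aryl and styryl destined to be cis in the ring. The step needs one ketene-acetal geometry, one chair and deprotonation faster than attack of the base on the lactones; the acidity of the α-hydrogen, the hindered silylamide with in-situ silylation at low temperature and the weakly ionising medium are relied on for these. The same equatorial coumarinyl group dictates the E geometry of the new styryl alkene, and the aqueous acid releases acid 18 from silyl ester 17.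

Step 10
Reactants: 18 (2R,3R)-2-(7-methoxycoumarin-8-yl)-3-[(E)-2-(7-methoxycoumarin-8-yl)ethenyl]-3,6-dimethylhept-6-enoic acid
Product: 20 (2R,3R)-2-(7-methoxycoumarin-8-yl)-3-[(E)-2-(7-methoxycoumarin-8-yl)ethenyl]-3,6-dimethylhept-6-en-1-ol, via mixed anhydride 19 (not isolated)
Conditions: i-BuOCOCl, N-methylmorpholine, THF, −15 °C; then NaBH4, THF/H2O, 0 °C
Reagents that add atoms: none
Why: Chemoselective reduction of a carboxylic acid through its mixed carbonic anhydride, in which NaBH4 reduces the activated acyl group at 0 °C while the coumarin lactones and all alkenes should remain; neither stereocentre takes part.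

Step 11
Reactants: 20 (2R,3R)-2-(7-methoxycoumarin-8-yl)-3-[(E)-2-(7-methoxycoumarin-8-yl)ethenyl]-3,6-dimethylhept-6-en-1-ol
Product: 21 (2R,3R)-2-(7-methoxycoumarin-8-yl)-3-[(E)-2-(7-methoxycoumarin-8-yl)ethenyl]-3,6-dimethylhept-6-enal
Conditions: Dess–Martin periodinane, NaHCO3, CH2Cl2, 0 °C → rt; used crude
Reagents that add atoms: none
Why: Dess–Martin oxidation under bicarbonate buffering gives the α-aryl aldehyde without acid or base strong enough to epimerise the aryl-bearing carbon, and the aldehyde is carried on at once.

Step 12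
Reactants: 21 (2R,3R)-2-(7-methoxycoumarin-8-yl)-3-[(E)-2-(7-methoxycoumarin-8-yl)ethenyl]-3,6-dimethylhept-6-enal
Product: 22 (3R,4R)-3-(7-methoxycoumarin-8-yl)-4-[(E)-2-(7-methoxycoumarin-8-yl)ethenyl]-4,7-dimethylocta-1,7-diene
Conditions: Zn, CH2Br2, TiCl4, THF; then 21, CH2Cl2, 0 °C → rt
Reagents that add atoms: dibromomethane, BrCBr
Why: Takai–Lombardo methylenation, in which the non-basic geminal dizinc/titanium reagent converts the hindered, epimerisable aldehyde into the vinyl group without reacting with the lactone carbonyls and without scrambling the α-stereocentre.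

Step 13
Reactants: 22 (3R,4R)-3-(7-methoxycoumarin-8-yl)-4-[(E)-2-(7-methoxycoumarin-8-yl)ethenyl]-4,7-dimethylocta-1,7-diene
Product: 23 7-methoxy-8-{(E)-2-[(1R,2R)-2-(7-methoxycoumarin-8-yl)-1,4-dimethylcyclohex-3-en-1-yl]ethenyl}coumarin (CNP0156435.1)
Conditions: second-generation Grubbs catalyst (H2IMes)(PCy3)Cl2Ru=CHPh (5 mol %), CH2Cl2 (5 mM), 40 °C
Reagents that add atoms: none
Why: Ring-closing metathesis, in which the ruthenium carbene loads on the only monosubstituted vinyl group and closes the six-membered ring onto the 1,1-disubstituted alkene with loss of ethylene, the hindered E-styryl and the electron-poor coumarin alkenes staying out of the reaction and both stereocentres remaining untouched.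

**Compound list**

1 | umbelliferone (7-hydroxy-2H-chromen-2-one) | O=c1ccc2ccc(O)cc2o1 | starting material
2 | 7-hydroxy-8-(iminomethyl)coumarin (Duff aldimine, present in the flask as an iminium salt) | N=Cc1c(O)ccc2ccc(=O)oc12 | intermediate
3 | 7-hydroxy-2-oxo-2H-chromene-8-carbaldehyde | O=Cc1c(O)ccc2ccc(=O)oc12 | intermediate
4 | 7-methoxy-2-oxo-2H-chromene-8-carbaldehyde | COc1ccc2ccc(=O)oc2c1C=O | intermediate
5 | osthol (7-methoxy-8-(3-methylbut-2-en-1-yl)coumarin) | COc1ccc2ccc(=O)oc2c1CC=C(C)C | starting material
6 | 8-[(5,5-dimethyl-1,2,4-trioxolan-3-yl)methyl]-7-methoxycoumarin (ozonide, formed in the flask) | COc1ccc2ccc(=O)oc2c1CC1OOC(C)(C)O1 | intermediate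
7 | 2-(7-methoxycoumarin-8-yl)acetaldehyde | COc1ccc2ccc(=O)oc2c1CC=O | intermediate
8 | 2-(7-methoxycoumarin-8-yl)acetic acid | COc1ccc2ccc(=O)oc2c1CC(=O)O | intermediate
9 | hex-5-yn-2-one | CC(=O)CCC#C | starting material
10 | 2-methylhex-1-en-5-yne | C=C(C)CCC#C | intermediate
11 | [(1E)-2,5-dimethylhexa-1,5-dien-1-yl]dimethylalane (formed in the flask) | C[Al](C)/C=C(\C)CCC(C)=C | intermediate
12 | (1E)-1-iodo-2,5-dimethylhexa-1,5-diene | I/C=C(\C)CCC(C)=C | intermediate
13 | chlorobis(cyclopentadienyl)zirconium alkoxide of 14 (formed in the flask) | COc1ccc2ccc(=O)oc2c1[C@H](O[Zr](Cl)(C1C=CC=C1)C1C=CC=C1)/C=C(\C)CCC(C)=C | intermediate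
14 | 8-[(1R,2E)-1-hydroxy-3,6-dimethylhepta-2,6-dien-1-yl]-7-methoxycoumarin | COc1ccc2ccc(=O)oc2c1[C@H](O)/C=C(\C)CCC(C)=C | intermediate
15 | (1R,2E)-1-(7-methoxycoumarin-8-yl)-3,6-dimethylhepta-2,6-dien-1-yl 2-(7-methoxycoumarin-8-yl)acetate | COc1ccc2ccc(=O)oc2c1CC(=O)O[C@@H](c1c(OC)ccc2ccc(=O)oc12)/C=C(\C)CCC(C)=C | intermediate
16 | (Z)-trimethylsilyl ketene acetal of 15, aryl cis to OSiMe3 (formed in the flask) | COc1ccc2ccc(=O)oc2c1/C=C(\O[Si](C)(C)C)O[C@@H](c1c(OC)ccc2ccc(=O)oc12)/C=C(\C)CCC(C)=C | intermediate
17 | trimethylsilyl ester of 18 (formed in the flask) | COc1ccc2ccc(=O)oc2c1/C=C/[C@@](C)(CCC(C)=C)[C@H](c1c(OC)ccc2ccc(=O)oc12)C(=O)O[Si](C)(C)C | intermediate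
18 | (2R,3R)-2-(7-methoxycoumarin-8-yl)-3-[(E)-2-(7-methoxycoumarin-8-yl)ethenyl]-3,6-dimethylhept-6-enoic acid | COc1ccc2ccc(=O)oc2c1/C=C/[C@@](C)(CCC(C)=C)[C@H](c1c(OC)ccc2ccc(=O)oc12)C(=O)O | intermediate
19 | isobutyl carbonic mixed anhydride of 18 (formed in the flask) | COc1ccc2ccc(=O)oc2c1/C=C/[C@@](C)(CCC(C)=C)[C@H](c1c(OC)ccc2ccc(=O)oc12)C(=O)OC(=O)OCC(C)C | intermediate
20 | (2R,3R)-2-(7-methoxycoumarin-8-yl)-3-[(E)-2-(7-methoxycoumarin-8-yl)ethenyl]-3,6-dimethylhept-6-en-1-ol | COc1ccc2ccc(=O)oc2c1/C=C/[C@@](C)(CCC(C)=C)[C@H](c1c(OC)ccc2ccc(=O)oc12)CO | intermediate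
21 | (2R,3R)-2-(7-methoxycoumarin-8-yl)-3-[(E)-2-(7-methoxycoumarin-8-yl)ethenyl]-3,6-dimethylhept-6-enal | COc1ccc2ccc(=O)oc2c1/C=C/[C@@](C)(CCC(C)=C)[C@H](c1c(OC)ccc2ccc(=O)oc12)C=O | intermediate
22 | (3R,4R)-3-(7-methoxycoumarin-8-yl)-4-[(E)-2-(7-methoxycoumarin-8-yl)ethenyl]-4,7-dimethylocta-1,7-diene | COc1ccc2ccc(=O)oc2c1/C=C/[C@@](C)(CCC(C)=C)[C@H](c1c(OC)ccc2ccc(=O)oc12)C=C | intermediate
23 | 7-methoxy-8-{(E)-2-[(1R,2R)-2-(7-methoxycoumarin-8-yl)-1,4-dimethylcyclohex-3-en-1-yl]ethenyl}coumarin (CNP0156435.1) | COc1ccc2ccc(=O)oc2c1/C=C/[C@@]1(C)CCC(C)=C[C@H]1c1c(OC)ccc2ccc(=O)oc12 | target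

**Totals**

Total step count: 13.
Longest linear sequence: 9 steps (steps 5, 6, 7, 8, 9, 10, 11, 12, 13 from hex-5-yn-2-one; the same length from umbelliferone through steps 1, 2, 7–13).

**Steps most likely to fail**

Step 9. What may go wrong: addition of the silylamide to a coumarin lactone instead of α-deprotonation, leakage of the ketene-acetal geometry, or ionisation of the benzylic allylic C–O bond so that chirality transfer is lost. The fallback sets out from 4 and 14 and comes back at 21; it runs the rearrangement at the aldehyde oxidation level without strong base. Takai iodo-olefination of 4 (CHI3, CrCl2, THF, 0 °C) should give 8-[(E)-2-iodoethenyl]-7-methoxycoumarin F1. C–O coupling of F1 with carbinol 14 (CuI, 3,4,7,8-tetramethyl-1,10-phenanthroline, Cs2CO3, toluene, 80 °C) would give with retention of alkene geometry (1R,2E)-1-(7-methoxycoumarin-8-yl)-3,6-dimethylhepta-2,6-dien-1-yl (E)-2-(7-methoxycoumarin-8-yl)ethenyl ether F2. After filtration from the base, heating F2 in toluene (80–110 °C) should trigger the aliphatic Claisen rearrangement through the same chair (aryl trans to the ether oxygen, as in 16) and deliver aldehyde 21 directly, so that 15 to 20 are bypassed.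

Step 7. What may go wrong: poor facial selectivity or slow turnover in the chromium-mediated addition to the ortho,ortho-disubstituted aldehyde. The fallback sets out from 12 and 4 and comes back at 14; it is a catalytic asymmetric alkenylzinc addition. Iodine–lithium exchange on 12 (t-BuLi, Et2O, −78 °C) gives [(1E)-2,5-dimethylhexa-1,5-dien-1-yl]lithium F3, and transmetalation with EtZnCl gives ethyl[(1E)-2,5-dimethylhexa-1,5-dien-1-yl]zinc F4. After the lithium salts are sequestered with N,N,N',N'-tetraethylethylenediamine, addition of F4 to 4 is catalysed by (+)-3-exo-morpholinoisoborneol (the antipode expected to direct Re-face attack) in toluene/hexane at 0 °C, the alkenyl group transferring in preference to ethyl, to give 14.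

Step 10. What may go wrong: hydride attack at the carbonate carbonyl of the hindered mixed anhydride, which returns the acid, or competing reduction of a coumarin lactone. The fallback sets out from 18 and comes back at 21; it goes to the aldehyde without the alcohol. 1-Chloro-N,N,2-trimethylprop-1-en-1-amine (CH2Cl2, 0 °C, neutral) converts 18 into (2R,3R)-2-(7-methoxycoumarin-8-yl)-3-[(E)-2-(7-methoxycoumarin-8-yl)ethenyl]-3,6-dimethylhept-6-enoyl chloride F5, and LiAlH(Ot-Bu)3 in THF at −78 °C reduces F5 selectively to aldehyde 21, so that 20 and the oxidation are not needed.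

**Further compounds**

F1 | step 9 | 8-[(E)-2-iodoethenyl]-7-methoxycoumarin | COc1ccc2ccc(=O)oc2c1/C=C/I
F2 | step 9 | (1R,2E)-1-(7-methoxycoumarin-8-yl)-3,6-dimethylhepta-2,6-dien-1-yl (E)-2-(7-methoxycoumarin-8-yl)ethenyl ether | COc1ccc2ccc(=O)oc2c1/C=C/O[C@@H](c1c(OC)ccc2ccc(=O)oc12)/C=C(\C)CCC(C)=C
F3 | step 7 | [(1E)-2,5-dimethylhexa-1,5-dien-1-yl]lithium | [Li]/C=C(\C)CCC(C)=C
F4 | step 7 | ethyl[(1E)-2,5-dimethylhexa-1,5-dien-1-yl]zinc | CC[Zn]/C=C(\C)CCC(C)=C
F5 | step 10 | (2R,3R)-2-(7-methoxycoumarin-8-yl)-3-[(E)-2-(7-methoxycoumarin-8-yl)ethenyl]-3,6-dimethylhept-6-enoyl chloride | COc1ccc2ccc(=O)oc2c1/C=C/[C@@](C)(CCC(C)=C)[C@H](c1c(OC)ccc2ccc(=O)oc12)C(Cl)=O
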